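The runs were generated by integration for an exercise; noise was put on by code.

- At late times the target readings stay level within their scatter: from 10.0 min to 20.0 min, the readings of the two earlier runs average Y = 89.7 % of the substrate charged. With two candidate steps, the remainder is read as side product.

| flask | substrate | catalyst | remark | time |
|---|---|---|---|---|
| south-east | 4.6 mM | 1 mM (in portions, 2) | run made earlier; portions every 5.0 min |  |
| south-west | 13 mM | 1 mM (in portions, 2) | run made earlier; portions every 5.0 min |  |
| Tuesday's | 6.0 mM | 1.0 mM (in portions, 2) | the portions of catalyst follow each other after 5.0 min, the first at the start | 20 min |
| Wednesday's | 8.0 mM | 1.0 mM (in portions, 2) | the portions of catalyst follow each other after 5.0 min, the first at the start | 20 min |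
| Saturday's | 12 mM | 1.0 mM (in portions, 2) | the portions of catalyst follow each other after 5.0 min, the first at the start | 20 min |
| Friday's | 20 mM | 1.0 mM (in portions, 2) | the portions of catalyst follow each other after 5.0 min, the first at the start | 20 min |

- south-east (time / min: target / %): 2.00: 57; 5.00: 84; 10.0: 88; 15.0: 90; 20.0: 89
- south-west (time / min: target / %): 2.00: 59; 5.00: 84; 10.0: 90; 15.0: 88; 20.0: 93

(each reading ± 2 percentage points)

- candidate steps: substrate -> side product; substrate + catalyst -> catalyst + target
- "hardly changes" means that all values lie within two and a half points (for a concentration: within two and a half percent of the largest)

- amount of target at the end, in percent of the substrate charged for Tuesday's, Wednesday's, Saturday's, Friday's, in this order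
- how that number moves from the first to the last of them (rises, then falls / hardly changes / falls all the way / rises all the way / falls, then rises)

- The number to carry is β, the side product formed per target formed, 0.115, also called an inverse selectivity factor. On this scale 1 marks an even split and zero a clean flask, so this reading lies near the clean end.
- Write the side step's rate as k_s·c_A and the catalysed step's as k_c·c_C·c_A, with c_A the substrate and c_C the catalyst present. Their ratio is k_s/(k_c·c_C), and c_A has cancelled.
- β therefore carries the catalyst schedule inside it, and the recipes above repeat that schedule unchanged: 1.0 mM in 2 portions, 5.0 min apart.
- One number passes the test on the readings. The south-east run at 4.6 mM has a late mean of 89.0 %, which gives β = 0.124. The south-west run at 13 mM has a late mean of 90.3 %, which gives β = 0.107. Those means differ by 1.3 percentage points, and one reading scatters by 2 points.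
- My own reckoning is Y = 1/(1+β) = 89.7 % in each new flask, with a flat row. Friday's 20 mM lies beyond the simulated substrate range, but c_A has cancelled from the ratio of the two rates written above.
- The forecast gave 90 %, 90 %, 90 % and 90 %, a row that hardly changes, on the ground that “the yield depends on catalyst dose and timing, not on substrate concentration”.
- The flasks give 89.4 %, 89.4 %, 89.4 % and 89.4 %, a row that hardly changes.

    substrate → side product (k = 9.80 × 10⁻⁴ s⁻¹)
    substrate + catalyst → catalyst + target (k = 16.0 M⁻¹ s⁻¹)

- Tuesday's flask ends with 10.6 % of side product beside 89.4 % of target, so its β is 0.119. Friday's flask, charged with 3.33 times that substrate, gives 0.118. The side step is the main reason why target falls short of the charge in Friday's flask: with that step taken away, its target goes from 89.4 % to >99.9 %.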